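**Retrosynthetic overview**
- The target comes from the 6,8-dimethoxy lactone 22 by chelation-controlled cleavage of the C8 methyl ether; 22 comes from alkene hydrogenation of 21.
- 21 comes from cross-metathesis of (3R)-3-allyl-6,8-dimethoxyisochroman-1-one 14 with dec-9-en-5-one 20 (from a pentanoyl Weinreb amide and a pent-4-enyl Grignard).
- The lactone is the only ring formed (the benzene ring is bought). It is closed last on the aryl fragment by ortho-formylation, oxidation to the acid and lactonisation of homoallylic acetate 9.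
- The stereocentre and the key C–C bond come from a reagent-controlled asymmetric allylation of 3,5-dimethoxyphenylacetaldehyde 3 (allyl fragment 4, chiral borane 5).

Assumption: the E/Z mixture from step 10 is carried on unseparated (21 is written as its major E isomer), because step 11 removes the double bond.

**Route**

Step 1
Reactants: 1 2-(3,5-dimethoxyphenyl)acetic acid
Product: 2 2-(3,5-dimethoxyphenyl)ethan-1-ol
Conditions: BH3·THF (1.5 equiv), THF, 0 °C → rt; then H2O
Reagents that add atoms: none
Why: Borane reduction of a carboxylic acid to the primary alcohol is clean and leaves the aryl methyl ethers untouched.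

Step 2
Reactants: 2 2-(3,5-dimethoxyphenyl)ethan-1-ol
Product: 3 2-(3,5-dimethoxyphenyl)acetaldehyde
Conditions: Dess–Martin periodinane (1.2 equiv), CH2Cl2, 0 °C → rt, 45 min; used crude at once
Reagents that add atoms: none
Why: Dess–Martin oxidation is mild and non-basic, so the enolisable arylacetaldehyde is formed without aldol self-condensation or over-oxidation.

Step 3
Reactants: 3 2-(3,5-dimethoxyphenyl)acetaldehyde; 4 allylmagnesium bromide; 5 (+)-B-methoxydiisopinocampheylborane (the enantiomer made from (−)-α-pinene)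
Product: 8 (2R)-1-(3,5-dimethoxyphenyl)pent-4-en-2-ol, via B-allyldiisopinocampheylborane 6 (not isolated), via homoallyl diisopinocampheylborinate 7 (not isolated)
Conditions: 5 (1.3 equiv), 4 (1.25 equiv), Et2O, 0 °C → rt, 1 h; then 3, −78 °C, 3 h; then 3 M NaOH, 30% H2O2, 0 °C → rt
Reagents that add atoms: none
Why: Brown asymmetric allylboration through a chair Zimmerman–Traxler transition state, in which the (−)-α-pinene-derived isopinocampheyl groups deliver the allyl group to the Re face of the aldehyde and so set the (R) carbinol centre (typically above 90% ee; checked by chiral HPLC and upgradable by recrystallising 14).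

Step 4
Reactants: 8 (2R)-1-(3,5-dimethoxyphenyl)pent-4-en-2-ol
Product: 9 (2R)-1-(3,5-dimethoxyphenyl)pent-4-en-2-yl acetate
Conditions: Ac2O, pyridine, DMAP (cat.), CH2Cl2, 0 °C → rt
Reagents that add atoms: acetic anhydride CC(=O)OC(C)=O
Why: DMAP-catalysed O-acylation masks the alcohol for the Vilsmeier step with retention, since the C–O bond of the stereocentre is not broken.

Step 5
Reactants: 9 (2R)-1-(3,5-dimethoxyphenyl)pent-4-en-2-yl acetate
Product: 11 (2R)-1-(2-formyl-3,5-dimethoxyphenyl)pent-4-en-2-yl acetate, via aryl iminium chloride 10 (not isolated)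
Conditions: POCl3 (1.5 equiv), DMF, 0 °C → 60 °C; then aq. NaOAc, rt
Reagents that add atoms: N,N-dimethylformamide CN(C)C=O; water O
Why: Vilsmeier–Haack formylation of a 3,5-dimethoxy-alkylbenzene goes to the position ortho to the side chain and para to a methoxy group (the site between the two methoxy groups is hindered), and the acetate and isolated alkene are inert to the chloroiminium reagent.

Step 6
Reactants: 11 (2R)-1-(2-formyl-3,5-dimethoxyphenyl)pent-4-en-2-yl acetate
Product: 12 2-[(2R)-2-acetoxypent-4-en-1-yl]-4,6-dimethoxybenzoic acid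
Conditions: NaClO2, NaH2PO4, 2-methyl-2-butene (excess), t-BuOH/H2O, 0 °C → rt
Reagents that add atoms: sodium chlorite [Na+].[O-]Cl=O
Why: Pinnick oxidation converts the hindered aryl aldehyde to the acid, with the scavenger alkene trapping HOCl so the electron-rich ring and terminal alkene are spared.

Step 7
Reactants: 12 2-[(2R)-2-acetoxypent-4-en-1-yl]-4,6-dimethoxybenzoic acid
Product: 14 (3R)-3-allyl-6,8-dimethoxyisochroman-1-one, via hydroxy acid 13 (not isolated)
Conditions: LiOH·H2O, THF/MeOH/H2O, rt; then 2 M HCl to pH 1, rt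
Reagents that add atoms: none
Why: Saponification of the acetate followed by acid-promoted lactonisation closes the six-membered lactone by attack of the alcohol oxygen on the carboxyl carbon, so the stereocentre is retained.

Step 8
Reactants: 15 pentanoyl chloride
Product: 16 N-methoxy-N-methylpentanamide
Conditions: MeNHOMe·HCl, Et3N (2.2 equiv), CH2Cl2, 0 °C → rt
Reagents that add atoms: N,O-dimethylhydroxylamine hydrochloride CNOC.Cl
Why: Acylation of the hydroxylamine by the acid chloride gives the Weinreb amide needed for a clean single addition.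

Step 9
Reactants: 16 N-methoxy-N-methylpentanamide; 17 5-bromopent-1-ene
Product: 20 dec-9-en-5-one, via pent-4-enylmagnesium bromide 18 (not isolated), via magnesium hemiaminal chelate 19 (not isolated)
Conditions: 17, Mg, I2 (cat.), THF, rt → 40 °C; then 16, 0 °C; then 1 M HCl
Reagents that add atoms: none
Why: Weinreb ketone synthesis, in which the stable five-membered magnesium chelate prevents over-addition and releases the ketone only on acidic work-up.

Step 10
Reactants: 14 (3R)-3-allyl-6,8-dimethoxyisochroman-1-one; 20 dec-9-en-5-one (3 equiv)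
Product: 21 (3R)-6,8-dimethoxy-3-[(2E)-7-oxoundec-2-en-1-yl]isochroman-1-one
Conditions: Grubbs II (5 mol%), CH2Cl2, 40 °C
Reagents that add atoms: none
Why: Olefin cross-metathesis of two unhindered terminal alkenes is driven by loss of ethene and by the excess of the cheap partner, and does not touch the remote stereocentre, lactone or ketone.

Step 11
Reactants: 21 (3R)-6,8-dimethoxy-3-[(2E)-7-oxoundec-2-en-1-yl]isochroman-1-one
Product: 22 (3R)-6,8-dimethoxy-3-(7-oxoundecyl)isochroman-1-one
Conditions: H2 (1 atm), 10% Pd/C, EtOAc, rt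
Reagents that add atoms: none
Why: Catalytic hydrogenation saturates the disubstituted alkene (both isomers) and leaves the dialkyl ketone, the lactone and the non-benzylic C3–O bond intact.

Step 12
Reactants: 22 (3R)-6,8-dimethoxy-3-(7-oxoundecyl)isochroman-1-one
Product: 24 (3R)-8-hydroxy-6-methoxy-3-(7-oxoundecyl)isochroman-1-one, via aryloxydichloroborane 23 (not isolated)
Conditions: BCl3 (1 M in CH2Cl2, 3 equiv), CH2Cl2, −78 → 0 °C; then H2O
Reagents that add atoms: none
Why: Lewis-acid ether cleavage in which BCl3 chelates the lactone carbonyl and removes only the peri (C8) methyl group, leaving the C6 methoxy group and the stereocentre unchanged.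

**Compound list**
1 | 2-(3,5-dimethoxyphenyl)acetic acid | COc1cc(CC(=O)O)cc(OC)c1 | starting material
2 | 2-(3,5-dimethoxyphenyl)ethan-1-ol | COc1cc(CCO)cc(OC)c1 | intermediate
3 | 2-(3,5-dimethoxyphenyl)acetaldehyde | COc1cc(CC=O)cc(OC)c1 | intermediate
4 | allylmagnesium bromide (1 M in Et2O) | C=CC[Mg]Br | starting material
5 | (+)-B-methoxydiisopinocampheylborane, from (−)-α-pinene | COB([C@H]1C[C@H]2C[C@@H]([C@@H]1C)C2(C)C)[C@H]1C[C@H]2C[C@@H]([C@@H]1C)C2(C)C | starting material
6 | B-allyldiisopinocampheylborane, (−)-α-pinene series (not isolated) | C=CCB([C@H]1C[C@H]2C[C@@H]([C@@H]1C)C2(C)C)[C@H]1C[C@H]2C[C@@H]([C@@H]1C)C2(C)C | intermediate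
7 | (2R)-1-(3,5-dimethoxyphenyl)pent-4-en-2-yl diisopinocampheylborinate (not isolated) | C=CC[C@@H](OB([C@H]1C[C@H]2C[C@@H]([C@@H]1C)C2(C)C)[C@H]1C[C@H]2C[C@@H]([C@@H]1C)C2(C)C)Cc1cc(OC)cc(OC)c1 | intermediate
8 | (2R)-1-(3,5-dimethoxyphenyl)pent-4-en-2-ol | C=CC[C@@H](O)Cc1cc(OC)cc(OC)c1 | intermediate
9 | (2R)-1-(3,5-dimethoxyphenyl)pent-4-en-2-yl acetate | C=CC[C@@H](OC(C)=O)Cc1cc(OC)cc(OC)c1 | intermediate
10 | {2-[(2R)-2-acetoxypent-4-en-1-yl]-4,6-dimethoxyphenyl}methylidene(dimethyl)ammonium chloride (not isolated) | C=CC[C@@H](OC(C)=O)Cc1cc(OC)cc(OC)c1C=[N+](C)C.[Cl-] | intermediate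
11 | (2R)-1-(2-formyl-3,5-dimethoxyphenyl)pent-4-en-2-yl acetate | C=CC[C@@H](OC(C)=O)Cc1cc(OC)cc(OC)c1C=O | intermediate
12 | 2-[(2R)-2-acetoxypent-4-en-1-yl]-4,6-dimethoxybenzoic acid | C=CC[C@@H](OC(C)=O)Cc1cc(OC)cc(OC)c1C(=O)O | intermediate
13 | 2-[(2R)-2-hydroxypent-4-en-1-yl]-4,6-dimethoxybenzoic acid (not isolated) | C=CC[C@@H](O)Cc1cc(OC)cc(OC)c1C(=O)O | intermediate
14 | (3R)-3-allyl-6,8-dimethoxyisochroman-1-one | C=CC[C@@H]1Cc2cc(OC)cc(OC)c2C(=O)O1 | intermediate
15 | pentanoyl chloride | CCCCC(=O)Cl | starting material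
16 | N-methoxy-N-methylpentanamide | CCCCC(=O)N(C)OC | intermediate
17 | 5-bromopent-1-ene | BrCCCC=C | starting material
18 | pent-4-en-1-ylmagnesium bromide (not isolated) | C=CCCC[Mg]Br | intermediate
19 | bromomagnesium 5-[methoxy(methyl)amino]dec-9-en-5-olate (not isolated) | CCCCC(CCCC=C)(O[Mg]Br)N(C)OC | intermediate
20 | dec-9-en-5-one | CCCCC(=O)CCCC=C | intermediate
21 | (3R)-6,8-dimethoxy-3-[(2E)-7-oxoundec-2-en-1-yl]isochroman-1-one | CCCCC(=O)CCC/C=C/C[C@@H]1Cc2cc(OC)cc(OC)c2C(=O)O1 | intermediate
22 | (3R)-6,8-dimethoxy-3-(7-oxoundecyl)isochroman-1-one | CCCCC(=O)CCCCCC[C@@H]1Cc2cc(OC)cc(OC)c2C(=O)O1 | intermediate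
23 | (3R)-8-(dichloroboryloxy)-6-methoxy-3-(7-oxoundecyl)isochroman-1-one (not isolated) | CCCCC(=O)CCCCCC[C@@H]1Cc2cc(OC)cc(OB(Cl)Cl)c2C(=O)O1 | intermediate
24 | (3R)-8-hydroxy-6-methoxy-3-(7-oxoundecyl)isochroman-1-one | CCCCC(=O)CCCCCC[C@@H]1Cc2cc(OC)cc(O)c2C(=O)O1 | target

**Totals**
Total step count: 12.
Longest linear sequence: 10 steps (1 → 2 → 3 → 8 → 9 → 11 → 12 → 14 → 21 → 22 → 24, that is steps 1–7 and 10–12). Steps 8–9 are a two-step side branch that supplies 20.

**The three steps most likely to fail, with fallbacks**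

Step 3 (asymmetric allylation). The arylacetaldehyde 3 is enolisable and the enantiomeric excess may fall short of what a single enantiomer needs. The fallback sets out from 3 and comes back at 8. Corey–Chaykovsky methylenation of 3 (Me3S+ I−, NaH, DMSO/THF, 0 °C) gives racemic 2-(3,5-dimethoxybenzyl)oxirane F1. Jacobsen hydrolytic kinetic resolution with (S,S)-(salen)Co(III)OAc (0.5 mol%) and 0.55 equiv of water (the catalyst antipode that hydrolyses the (R)-epoxide) leaves (S)-2-(3,5-dimethoxybenzyl)oxirane F2 in over 99% ee. Copper-catalysed opening of F2 at its terminal carbon with vinylmagnesium bromide (CuI 10 mol%, THF, −40 °C) gives 8 without touching the stereocentre.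

Step 5 (Vilsmeier–Haack formylation). Some attack at the position between the two methoxy groups, or sluggish conversion of the acetate, is possible. The fallback sets out from 8 and comes back at 14, replacing steps 4–7. NBS (1.0 equiv, MeCN, −20 → 0 °C) brominates the ring ortho to the side chain, much faster than it attacks the isolated alkene, to give (2R)-1-(2-bromo-3,5-dimethoxyphenyl)pent-4-en-2-ol F3. Treatment of F3 with n-BuLi (2.2 equiv, THF, −78 °C: alkoxide formation, then bromine–lithium exchange), CO2 and then 2 M HCl gives hydroxy acid 13, which closes to 14.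

Step 6 (Pinnick oxidation). HOCl that escapes the scavenger can chlorinate the electron-rich ring or add to the terminal alkene. The fallback sets out from 11 and comes back at 14, replacing steps 6–7 with a chlorine-free oxidation at the lactol level. Methanolysis of the acetate (K2CO3, MeOH, rt) frees the hydroxy aldehyde, which closes to (3R)-3-allyl-6,8-dimethoxyisochroman-1-ol F4 (mixture of C1 epimers). Fétizon oxidation of F4 (Ag2CO3 on Celite, toluene, reflux) gives lactone 14.

**Further compounds**
F1 | step 3 | racemic 2-(3,5-dimethoxybenzyl)oxirane | COc1cc(CC2CO2)cc(OC)c1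
F2 | step 3 | (S)-2-(3,5-dimethoxybenzyl)oxirane | COc1cc(C[C@H]2CO2)cc(OC)c1
F3 | step 5 | (2R)-1-(2-bromo-3,5-dimethoxyphenyl)pent-4-en-2-ol | C=CC[C@@H](O)Cc1cc(OC)cc(OC)c1Br
F4 | step 6 | (3R)-3-allyl-6,8-dimethoxyisochroman-1-ol (C1 epimers) | C=CC[C@@H]1Cc2cc(OC)cc(OC)c2C(O)O1
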